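The earlier runs and the new flask are calculated from invented constants.

0.332 M of partner is what I can spend on Thursday's, Saturday's and Wednesday's flasks alike: the charge less the protic impurity, which I assume takes its own amount of partner first. Partner is the reagent I balance, and from Saturday's on usable partner is less than the starting material charged, so in those flasks it is the limiting reagent.

in all of them: protic impurity 0.0185 M
- north-west: starting material 0.20 M; partner 0.24 M; second substrate 0.74 M (in portions, 4); run made earlier; portions every 5.0 s
- south-west: starting material 0.20 M; partner 0.18 M; second substrate 0.74 M (in portions, 4); run made earlier; portions every 5.0 s
- Thursday's: starting material 0.20 M; partner 0.351 M; second substrate 0.740 M (in portions, 4); the portions of second substrate follow each other after 5.0 s, the first at the start; time 2.0 min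
- Saturday's: starting material 0.40 M; partner 0.351 M; second substrate 0.740 M (in portions, 4); the portions of second substrate follow each other after 5.0 s, the first at the start; time 2.0 min
- Wednesday's: starting material 0.80 M; partner 0.351 M; second substrate 0.740 M (in portions, 4); the portions of second substrate follow each other after 5.0 s, the first at the start; time 2.0 min

| run | time / s | target / % | starting material / % |
|---|---|---|---|
| north-west | 10.0 | 44 | 6 |
| north-west | 12.0 | 44 | 3 |
| north-west | 20.0 | 43 | 0 |
| north-west | 30.0 | 47 | 0 |
| north-west | 50.0 | 44 | 0 |
| north-west | 80.0 | 42 | 1 |
| south-west | 10.0 | 30 | 7 |
| south-west | 12.0 | 32 | 5 |
| south-west | 20.0 | 30 | 0 |
| south-west | 30.0 | 29 | 4 |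
| south-west | 40.0 | 33 | 0 |
| south-west | 60.0 | 28 | 0 |
| south-west | 80.0 | 29 | 0 |

(scatter of a reading: 1.5 percentage points)

- [target] at the end for Thursday's, Saturday's, Wednesday's, in this order
- the shape of the row from first to last (falls all the way / rises, then falls / falls, then rises / rises all the way / hardly changes)

- percent here means starting material units held: one side product counts as two
- on the list of suspects stand: partner + protic impurity -> quenched reagent; starting material + partner -> target; second substrate + partner -> second product; partner -> decomposed reagent; starting material + second substrate -> cross product; starting material + target -> side product
- "hardly changes" means that all values lie within two and a half points (for a concentration: within two and a half percent of the largest)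

I build the flask up one step at a time. With the main step alone, [target] is the smaller of starting material and usable partner, so the row reads 0.200 M, 0.332 M, 0.332 M. Now I let second substrate compete for partner, and I take the size of the loss from the earlier runs, whose readings hold whatever else ran in them too. At 10.0 s the north-west run reads 0.0880 M of target from 0.222 M of usable partner, and the south-west run reads 0.0600 M from 0.162 M. As readings, that is 0.397 and 0.372 target per usable partner, and carrying the first ratio over gives my estimate for Thursday's of 0.132 M.

Last I add starting material + target -> side product, where one event removes one of each. Once starting material is used up, and the north-west run reads 0% of it at 20.0 s, the balance reads: [target] equals two times the partner that reached starting material, less the starting material charged, plus [cross product]. Two times usable partner less the starting material charged I call the target room −0.135 M, here for Wednesday's; Saturday's has 0.265 M. Wednesday's charge is larger than two times usable partner, so its room is negative and any target left there must be paid for by cross product. I commit to a row that rises to Saturday's and falls at Wednesday's.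

The forecast gives 0.11 M, 0.19 M, 0.26 M, shape rises all the way, on the ground that “More starting material captures more partner, so target rises throughout”. We part in direction at Wednesday's.

The flasks give 0.124 M, 0.137 M, 0.0239 M: rises, then falls.

    partner + protic impurity → quenched reagent (k = 66.5 L mol⁻¹ s⁻¹)
    starting material + partner → target (k = 2.44 L mol⁻¹ s⁻¹)
    second substrate + partner → second product (k = 0.710 L mol⁻¹ s⁻¹)
    partner → decomposed reagent (k = 0.0201 s⁻¹)
    starting material + second substrate → cross product (k = 0.360 L mol⁻¹ s⁻¹)
    starting material + target → side product (k = 1.01 L mol⁻¹ s⁻¹)

In Wednesday's flask at 0.250 min, partner stands at 0.00661% of its charge and starting material at 5.31%, while side product already holds 68.5%. By 2.00 min starting material stands at 0%, cross product at 27.2% and target at 2.99%, each in percent of the starting material charged. Wednesday's room of −0.135 M, less two times the sum of second product and decomposed reagent, plus cross product, comes to 0.0239 M. The same sum from Saturday's room of 0.265 M comes to 0.137 M.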